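The autumn flask held 18.3 % of its substrate at 5.00 d, and from that reading I took 2.04 d as the half-life of the substrate at 5 °C, the time in which c(substrate) falls by a factor of two, reading the run as pseudo-first-order with the gas held. At the last dawn reading, substrate and product added up to >99.9 %, so I expected product as the end state, and my decision was whether to leave the new flasks for 8.0 d or longer.

| setting | dawn | autumn | cedar | ash | oak |
|---|---|---|---|---|---|
| substrate | 0.0050 M | 0.020 M | 0.010 M | 0.010 M | 0.010 M |
| gas | 4.3 mM (held) | 4.3 mM (held) | 4.3 mM (held) | 4.3 mM (held) | 4.3 mM (held) |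
| temperature | −20 °C | 5 °C | 25 °C | −15 °C | 5 °C |
| remark | run made earlier | run made earlier |  |  |  |
| time |  |  | 8.0 d | 8.0 d | 8.0 d |

| run | time / d | product / % | substrate / % |
|---|---|---|---|
| dawn | 5.00 | 3.3 | 96.5 |
| dawn | 8.00 | 5.6 | 94.3 |
| dawn | 12.0 | 7.7 | 91.5 |
| dawn | 15.0 | 9.8 | 90.2 |
| dawn | 30.0 | 19.2 | 81.1 |
| dawn | 40.0 | 24.4 | 75.5 |
| dawn | 60.0 | 34.4 | 65.6 |
| autumn | 0.833 | 22.7 | 76.5 |
| autumn | 3.00 | 62.7 | 37.1 |
| autumn | 5.00 | 81.9 | 18.3 |
| autumn | 8.00 | 93.5 | 5.9 |
| autumn | 10.0 | 97.4 | 3.1 |
| autumn | 15.0 | 99.3 | 0.2 |

(scatter of a reading: 0.3 percentage points)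

- at the start none of the gas is in solution

* the best flask by amount of product, in percent of the substrate charged; "all alike" if 1.5 percentage points covers them all (cedar / ash / oak / all alike)
* amount of product at the end, in percent of the substrate charged, cedar
* amount of product at the end, in percent of the substrate charged, ash
* amount of product at the end, in percent of the substrate charged, oak

Oak stood at the temperature of autumn, so I counted 3.92 half-lives in its 8.0 d, which left 6.61 % of the substrate and gave 93.4 % product. The dawn run, read the same way at its last reading, had a half-life of 98.6 d at −20 °C, which was longer by a factor of 48.3 than the half-life I had taken from autumn at 5 °C. To leave one part in 100 by that time, cedar needed a half-life of 1.20 d or shorter, which asked for a shortening by a factor of 1.70 on warming from 5 °C to 25 °C, far smaller than the factor between dawn and autumn. Ash stood at −15 °C, close to dawn, and 8.0 d was 0.0811 of the dawn half-life, so I expected ash to be far from its end state, and I kept the time as planned.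

The forecast named cedar as the best flask, with 99.5 % in cedar, 12 % in ash and 93.5 % in oak, on the ground that “Each run is cleanly first order in substrate”; its oak differed from mine by 0.11 percentage points.

The flasks gave 99.4 % product in cedar, 13.3 % in ash and 95.0 % in oak, so cedar was best.

    crystals ⇌ leaving ligand, rate k1*(cs1 - [leaving ligand]) while solid is left; crystals form when [leaving ligand] > cs1 (solubility = 3.70 mM, k = 0.0490 /min)
    reagent + intermediate → product (k = 16.0 /M/min, Ea = 53.0 kJ/mol)
    gas ⇌ reagent, rate k3*(csat - [reagent]) (kL = 0.00220 /min)
    substrate ⇌ intermediate + leaving ligand (K = 4.70 × 10⁻⁵ M, k = 3.80 × 10⁻⁴ /min, Ea = 102 kJ/mol, ΔH = −70.0 kJ/mol)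
    (constants at 5 °C)

Oak, counted at 2.04 d, was to keep 6.61 % of its substrate and kept 5.0 %. Cedar, left for 3.0 d, still held 17.7 % of its substrate, which gave an average half-life of 1.20 d, level with the 1.20 d it needed and shorter by a factor of 1.70 than the 2.04 d I had read from the autumn run. At 8.00 d, cedar held 0.55 % of its substrate.

The readings stem from a simulated flask on assumed constants; noise was put on by code.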